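**Retrosynthetic overview**
- Target ⇒ macrocyclic diol (free OH at C-6 and C-15, germacrane numbering) + (Z)-2-(acetoxymethyl)but-2-enoic acid; the primary C-15 alcohol is esterified selectively at the end.
- Ten-membered carbocycle (formed last) ⇒ C-6–C-7 bond by a chiral phosphoric acid-catalysed intramolecular allylboration of an enal by a butenolide-embedded allylboronate; this sets C-6 and C-7 and unveils the α-methylene lactone.
- Butenolide (five-membered ring, formed first) with C-8 ⇒ D-proline α-aminoxylation of an achiral aldehyde, bromo-Horner–Wadsworth–Emmons olefination, lactonisation; the CH2B group comes from a Negishi coupling.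
- Achiral C-6…C-7 chain ⇒ B-alkyl Suzuki coupling (C-3–C-4) of a dienol (from pent-4-yn-1-ol; E-1(10) olefin) with a Z-iodoalkene (from monosilylated but-2-yne-1,4-diol; ring-cis 4,5-olefin).

Assumption: the SMILES is taken literally (lactone oxygen on C-8; 1(10)-E; C-3 and C-6 cis on the 4,5-olefin; 6R,7S,8S), atoms are written C-1 to C-15 in germacrane numbering, and compound 1 is taken as a catalogue compound (otherwise one monosilylation of but-2-yne-1,4-diol).

**Route**

Step 1
Reactants: 1 4-[(tert-butyldimethylsilyl)oxy]but-2-yn-1-ol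
Product: 2 (2Z)-4-[(tert-butyldimethylsilyl)oxy]-3-iodobut-2-en-1-ol
Conditions: NaAlH2(OCH2CH2OMe)2 (Red-Al), THF, 0 °C; then I2, −78 °C to 0 °C
Reagents that add atoms: iodine (II)
Why: Hydroxyl-directed trans-hydroalumination puts aluminium on the distal alkyne carbon cis to CH2OH and iodinolysis with retention gives the Z-iodoalkene, which fixes the later cis relation of C-3 and C-6 on the C-4=C-5 olefin (low temperature suppresses loss of the silyloxy group to an allene).

Step 2
Reactants: 2 (2Z)-4-[(tert-butyldimethylsilyl)oxy]-3-iodobut-2-en-1-ol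
Product: 3 (2Z)-1-[(tert-butyldimethylsilyl)oxy]-2-iodo-4-[(triethylsilyl)oxy]but-2-ene
Conditions: Et3SiCl, imidazole, CH2Cl2, 0 °C
Reagents that add atoms: chlorotriethylsilane (CC[Si](Cl)(CC)CC)
Why: Routine silyl ether formation; the TES ether on O-6 can later be removed by mild acid while the TBS ether on O-15 stays.

Step 3
Reactants: 4 pent-4-yn-1-ol
Product: 6 (4E)-4-methylhepta-4,6-dien-1-ol, via alkenylalane 5 (not isolated)
Conditions: AlMe3 (3 equiv), Cp2ZrCl2 (25 mol%), CH2Cl2, 0 °C to rt; then vinyl bromide, ZnCl2, Pd(PPh3)4 (5 mol%), THF, rt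
Reagents that add atoms: trimethylaluminium (C[Al](C)C); vinyl bromide (C=CBr)
Why: Negishi zirconium-catalysed syn-carboalumination places the methyl on the internal alkyne carbon and the alkenylalane is cross-coupled with retention (Negishi coupling), so the trisubstituted C-1=C-10 olefin is formed as the E isomer only.

Step 4
Reactants: 6 (4E)-4-methylhepta-4,6-dien-1-ol; 3 (2Z)-1-[(tert-butyldimethylsilyl)oxy]-2-iodo-4-[(triethylsilyl)oxy]but-2-ene
Product: 8 (4E,8E)-8-{[(tert-butyldimethylsilyl)oxy]methyl}-4-methyl-10-[(triethylsilyl)oxy]deca-4,8-dien-1-ol, via alkylborane 7 (not isolated)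
Conditions: 9-BBN-H (2.3 equiv), THF, 0 °C to rt; then 3, Pd(dppf)Cl2·CH2Cl2 (5 mol%), AsPh3, Cs2CO3, DMF–H2O, rt
Reagents that add atoms: none
Why: 9-BBN adds only to the terminal CH2 of the diene (the hydroxyl is held as its borinate) and the B-alkyl Suzuki–Miyaura coupling with the vinyl iodide proceeds with retention, joining C-3 to C-4 cis to C-6 before any stereocentre exists.

Step 5
Reactants: 8 (4E,8E)-8-{[(tert-butyldimethylsilyl)oxy]methyl}-4-methyl-10-[(triethylsilyl)oxy]deca-4,8-dien-1-ol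
Product: 9 (4E,8E)-8-{[(tert-butyldimethylsilyl)oxy]methyl}-4-methyl-10-[(triethylsilyl)oxy]deca-4,8-dienal
Conditions: Dess–Martin periodinane, NaHCO3, CH2Cl2, 0 °C to rt
Reagents that add atoms: none
Why: Dess–Martin oxidation of the only free alcohol gives the C-7 aldehyde under buffered conditions that leave both silyl ethers and both olefins untouched.

Step 6
Reactants: 10 methyl 2-[bis(2,2,2-trifluoroethoxy)phosphoryl]acetate
Product: 12 methyl 2-bromo-2-[bis(2,2,2-trifluoroethoxy)phosphoryl]acetate, via dibromophosphonate 11 (not isolated)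
Conditions: NaH (2.2 equiv), THF, 0 °C; Br2 (2.1 equiv); then SnCl2·2H2O, EtOH–H2O, 0 °C
Reagents that add atoms: bromine (BrBr)
Why: Exhaustive α-bromination followed by removal of one bromine with divalent tin (halogenation/reductive monodehalogenation) avoids the mono/di mixtures of direct monobromination and gives the reagent for E-selective α-bromoacrylate formation.

Step 7
Reactants: 9 (4E,8E)-8-{[(tert-butyldimethylsilyl)oxy]methyl}-4-methyl-10-[(triethylsilyl)oxy]deca-4,8-dienal; 12 methyl 2-bromo-2-[bis(2,2,2-trifluoroethoxy)phosphoryl]acetate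
Product: 14 methyl (2E,4S,6E,10E)-2-bromo-10-{[(tert-butyldimethylsilyl)oxy]methyl}-6-methyl-4-[(phenylamino)oxy]-12-[(triethylsilyl)oxy]dodeca-2,6,10-trienoate, via aminoxy aldehyde 13 (not isolated)
Conditions: D-proline (20 mol%), PhNO, CHCl3, 4 °C; then preformed potassium salt of 12 (12, KOt-Bu, 18-crown-6), THF, −78 to −40 °C
Reagents that add atoms: nitrosobenzene (O=Nc1ccccc1)
Why: Proline enamine catalysis (α-aminoxylation) delivers the nitroso oxygen to one enamine face, D-proline giving the (S)-configured C-8–O centre as the first stereocentre (this reaction class routinely gives ≥97% ee), and the in-situ Horner–Wadsworth–Emmons reaction with the trifluoroethyl bromophosphonate places the ester cis to C-8 (2E) as required for lactonisation.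

Step 8
Reactants: 14 methyl (2E,4S,6E,10E)-2-bromo-10-{[(tert-butyldimethylsilyl)oxy]methyl}-6-methyl-4-[(phenylamino)oxy]-12-[(triethylsilyl)oxy]dodeca-2,6,10-trienoate
Product: 17 (5S)-3-bromo-5-[(2E,6E)-6-{[(tert-butyldimethylsilyl)oxy]methyl}-8-hydroxy-2-methylocta-2,6-dien-1-yl]furan-2(5H)-one, via hydroxy ester 15 (not isolated), via silyl lactone 16 (not isolated)
Conditions: Cu(OAc)2·H2O (30 mol%), MeOH, rt; then PPTS (20 mol%), MeOH, 0 °C to rt
Reagents that add atoms: none
Why: Copper-catalysed N–O cleavage frees the C-8 hydroxyl, which lactonises onto the cis ester to give the butenolide without touching the stereocentre, and PPTS in methanol then removes the TES ether selectively over the primary TBS ether.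

Step 9
Reactants: 17 (5S)-3-bromo-5-[(2E,6E)-6-{[(tert-butyldimethylsilyl)oxy]methyl}-8-hydroxy-2-methylocta-2,6-dien-1-yl]furan-2(5H)-one
Product: 18 (5S)-5-[(2E,6E)-6-{[(tert-butyldimethylsilyl)oxy]methyl}-8-hydroxy-2-methylocta-2,6-dien-1-yl]-3-[(4,4,5,5-tetramethyl-1,3,2-dioxaborolan-2-yl)methyl]furan-2(5H)-one
Conditions: ICH2Bpin, Zn dust, LiCl, THF, rt; then 17, Pd(OAc)2 (5 mol%), SPhos (10 mol%), THF, rt
Reagents that add atoms: 2-(iodomethyl)-4,4,5,5-tetramethyl-1,3,2-dioxaborolane (CC1(C)OB(CI)OC1(C)C)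
Why: Negishi coupling of the α-boryl alkylzinc iodide with the alkenyl bromide runs under neutral conditions (free hydroxyl tolerated, no base to epimerise C-8) and turns the bromobutenolide into a ring-locked 2-carbonyl allylboronate.

Step 10
Reactants: 18 (5S)-5-[(2E,6E)-6-{[(tert-butyldimethylsilyl)oxy]methyl}-8-hydroxy-2-methylocta-2,6-dien-1-yl]-3-[(4,4,5,5-tetramethyl-1,3,2-dioxaborolan-2-yl)methyl]furan-2(5H)-one
Product: 21 (3aS,4R,5E,9E,11aS)-6-{[(tert-butyldimethylsilyl)oxy]methyl}-4-hydroxy-10-methyl-3-methylidene-3a,4,7,8,11,11a-hexahydrocyclodeca[b]furan-2(3H)-one, via enal 19 (not isolated), via borate ester 20 (not isolated)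
Conditions: MnO2, CH2Cl2, rt; filter; then (S)-TRIP [(S)-3,3'-bis(2,4,6-triisopropylphenyl)-1,1'-binaphthyl-2,2'-diyl hydrogen phosphate] (10 mol%), 4 Å MS, toluene (0.002 M), 0 °C to rt; aq. NaHCO3
Reagents that add atoms: none
Why: Proposed new method: a metal-free, chiral phosphoric acid-catalysed macrocyclising allylboration of a butenolide-embedded 2-carbonyl allylboronate onto a tethered enal (after routine MnO2 allylic oxidation), the closest known reaction types being the intermolecular phosphoric acid-catalysed allylboration of aldehydes with allyl pinacolboronates and the Brønsted acid-accelerated additions of acyclic 2-alkoxycarbonyl allylboronates that give α-methylene-γ-lactones; the acid hydrogen-bonds to a boronate oxygen while its P=O holds the formyl C–H, so the C-6–C-7 bond forms through a closed six-membered chair in which the lactone ring locks C-8 trans to the CH2B carbon (E-crotyl type, hence the anti C-6/C-7 relation with the enal substituent equatorial), C-6 adds to the butenolide face opposite the C-9 substituent (trans-fused lactone, 7S from 8S), and the (S)-catalyst, chosen for its expected Si-face preference on the aldehyde, reinforces the 6R outcome, while the double bond moves to the exocyclic position so that the α-methylene lactone and the ten-membered ring arise in one event (high dilution against oligomerisation).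

Step 11
Reactants: 21 (3aS,4R,5E,9E,11aS)-6-{[(tert-butyldimethylsilyl)oxy]methyl}-4-hydroxy-10-methyl-3-methylidene-3a,4,7,8,11,11a-hexahydrocyclodeca[b]furan-2(3H)-one
Product: 22 (3aS,4R,5E,9E,11aS)-4-hydroxy-6-(hydroxymethyl)-10-methyl-3-methylidene-3a,4,7,8,11,11a-hexahydrocyclodeca[b]furan-2(3H)-one
Conditions: HF·pyridine, pyridine, THF, 0 °C to rt
Reagents that add atoms: none
Why: Buffered fluoride desilylation removes the primary TBS ether without nucleophilic or basic conditions that would add to the α-methylene lactone or move the lactone to O-6.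

Step 12
Reactants: 23 ethyl but-2-ynoate
Product: 25 ethyl (2Z)-2-(hydroxymethyl)but-2-enoate, via vinylalane 24 (not isolated)
Conditions: i-Bu2AlH, N-methylmorpholine N-oxide, THF, 0 °C; then CH2O (gas from cracked paraformaldehyde), 0 °C to rt
Reagents that add atoms: formaldehyde (C=O)
Why: Syn-hydroalumination of the ynoate (vinylalumination) gives the α-alumino enoate with the methyl cis to the ester, and trapping with formaldehyde with retention gives the angelate-type (Z) hydroxymethyl ester.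

Step 13
Reactants: 25 ethyl (2Z)-2-(hydroxymethyl)but-2-enoate
Product: 26 (2Z)-2-(hydroxymethyl)but-2-enoic acid
Conditions: LiOH·H2O, THF–H2O, 0 °C; then 1 M HCl
Reagents that add atoms: lithium hydroxide ([Li+].[OH-])
Why: Cold saponification cleaves the ethyl ester without isomerising the trisubstituted olefin.

Step 14
Reactants: 26 (2Z)-2-(hydroxymethyl)but-2-enoic acid
Product: 27 (2Z)-2-[(acetyloxy)methyl]but-2-enoic acid
Conditions: Ac2O, pyridine, 0 °C to rt; then H2O
Reagents that add atoms: acetic anhydride (CC(=O)OC(C)=O)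
Why: O-Acetylation of the primary alcohol; the transient mixed anhydride of the acid is hydrolysed on aqueous work-up.

Step 15
Reactants: 22 (3aS,4R,5E,9E,11aS)-4-hydroxy-6-(hydroxymethyl)-10-methyl-3-methylidene-3a,4,7,8,11,11a-hexahydrocyclodeca[b]furan-2(3H)-one; 27 (2Z)-2-[(acetyloxy)methyl]but-2-enoic acid
Product: 29 [(3aS,4R,5E,9E,11aS)-4-hydroxy-10-methyl-3-methylidene-2-oxo-2,3,3a,4,7,8,11,11a-octahydrocyclodeca[b]furan-6-yl]methyl (2Z)-2-[(acetyloxy)methyl]but-2-enoate (CNP0184624.2), via mixed anhydride 28 (not isolated)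
Conditions: 27, 2,4,6-trichlorobenzoyl chloride, Et3N, toluene, 0 °C; then 22, DMAP (0.2 equiv), −20 to 0 °C
Reagents that add atoms: none
Why: Yamaguchi esterification acylates the unhindered primary allylic C-15 alcohol much faster than the secondary C-6 alcohol next to the ring fusion, and the mixed-anhydride protocol is the standard way to transfer angelate-type Z-acids without Z to E isomerisation.

**Compound list**

1 | 4-[(tert-butyldimethylsilyl)oxy]but-2-yn-1-ol | OCC#CCO[Si](C)(C)C(C)(C)C | starting material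
2 | (2Z)-4-[(tert-butyldimethylsilyl)oxy]-3-iodobut-2-en-1-ol | OC/C=C(\I)CO[Si](C)(C)C(C)(C)C | intermediate
3 | (2Z)-1-[(tert-butyldimethylsilyl)oxy]-2-iodo-4-[(triethylsilyl)oxy]but-2-ene | CC[Si](CC)(CC)OC/C=C(\I)CO[Si](C)(C)C(C)(C)C | intermediate
4 | pent-4-yn-1-ol | OCCCC#C | starting material
5 | alkenylalane: (1E)-1-(dimethylalumanyl)-2-methyl-5-[(dimethylalumanyl)oxy]pent-1-ene (not isolated) | C[Al](C)OCCC/C(C)=C/[Al](C)C | intermediate
6 | (4E)-4-methylhepta-4,6-dien-1-ol | OCCC/C(C)=C/C=C | intermediate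
7 | alkylborane: 9-[(3E)-7-(9-borabicyclo[3.3.1]nonan-9-yloxy)-4-methylhept-3-en-1-yl]-9-borabicyclo[3.3.1]nonane (not isolated) | B1(CC/C=C(C)/CCCOB2C3CCCC2CCC3)C2CCCC1CCC2 | intermediate
8 | (4E,8E)-8-{[(tert-butyldimethylsilyl)oxy]methyl}-4-methyl-10-[(triethylsilyl)oxy]deca-4,8-dien-1-ol | OCCC/C(C)=C/CC/C(CO[Si](C)(C)C(C)(C)C)=C\CO[Si](CC)(CC)CC | intermediate
9 | (4E,8E)-8-{[(tert-butyldimethylsilyl)oxy]methyl}-4-methyl-10-[(triethylsilyl)oxy]deca-4,8-dienal | O=CCC/C(C)=C/CC/C(CO[Si](C)(C)C(C)(C)C)=C\CO[Si](CC)(CC)CC | intermediate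
10 | methyl 2-[bis(2,2,2-trifluoroethoxy)phosphoryl]acetate | COC(=O)CP(=O)(OCC(F)(F)F)OCC(F)(F)F | starting material
11 | dibromophosphonate: methyl 2,2-dibromo-2-[bis(2,2,2-trifluoroethoxy)phosphoryl]acetate (not isolated) | COC(=O)C(Br)(Br)P(=O)(OCC(F)(F)F)OCC(F)(F)F | intermediate
12 | methyl 2-bromo-2-[bis(2,2,2-trifluoroethoxy)phosphoryl]acetate (racemic) | COC(=O)C(Br)P(=O)(OCC(F)(F)F)OCC(F)(F)F | intermediate
13 | aminoxy aldehyde: (2S,4E,8E)-8-{[(tert-butyldimethylsilyl)oxy]methyl}-4-methyl-2-[(phenylamino)oxy]-10-[(triethylsilyl)oxy]deca-4,8-dienal (not isolated) | O=C[C@@H](ONc1ccccc1)C/C(C)=C/CC/C(CO[Si](C)(C)C(C)(C)C)=C\CO[Si](CC)(CC)CC | intermediate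
14 | methyl (2E,4S,6E,10E)-2-bromo-10-{[(tert-butyldimethylsilyl)oxy]methyl}-6-methyl-4-[(phenylamino)oxy]-12-[(triethylsilyl)oxy]dodeca-2,6,10-trienoate | COC(=O)/C(Br)=C\[C@@H](ONc1ccccc1)C/C(C)=C/CC/C(CO[Si](C)(C)C(C)(C)C)=C\CO[Si](CC)(CC)CC | intermediate
15 | hydroxy ester: methyl (2E,4S,6E,10E)-2-bromo-10-{[(tert-butyldimethylsilyl)oxy]methyl}-4-hydroxy-6-methyl-12-[(triethylsilyl)oxy]dodeca-2,6,10-trienoate (not isolated) | COC(=O)/C(Br)=C\[C@@H](O)C/C(C)=C/CC/C(CO[Si](C)(C)C(C)(C)C)=C\CO[Si](CC)(CC)CC | intermediate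
16 | silyl lactone: (5S)-3-bromo-5-[(2E,6E)-6-{[(tert-butyldimethylsilyl)oxy]methyl}-2-methyl-8-[(triethylsilyl)oxy]octa-2,6-dien-1-yl]furan-2(5H)-one (not isolated) | O=C1O[C@@H](C/C(C)=C/CC/C(CO[Si](C)(C)C(C)(C)C)=C\CO[Si](CC)(CC)CC)C=C1Br | intermediate
17 | (5S)-3-bromo-5-[(2E,6E)-6-{[(tert-butyldimethylsilyl)oxy]methyl}-8-hydroxy-2-methylocta-2,6-dien-1-yl]furan-2(5H)-one | O=C1O[C@@H](C/C(C)=C/CC/C(CO[Si](C)(C)C(C)(C)C)=C\CO)C=C1Br | intermediate
18 | (5S)-5-[(2E,6E)-6-{[(tert-butyldimethylsilyl)oxy]methyl}-8-hydroxy-2-methylocta-2,6-dien-1-yl]-3-[(4,4,5,5-tetramethyl-1,3,2-dioxaborolan-2-yl)methyl]furan-2(5H)-one | O=C1O[C@@H](C/C(C)=C/CC/C(CO[Si](C)(C)C(C)(C)C)=C\CO)C=C1CB2OC(C)(C)C(C)(C)O2 | intermediate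
19 | enal: (2E,6E)-3-{[(tert-butyldimethylsilyl)oxy]methyl}-7-methyl-8-{(2S)-5-oxo-4-[(4,4,5,5-tetramethyl-1,3,2-dioxaborolan-2-yl)methyl]-2,5-dihydrofuran-2-yl}octa-2,6-dienal (not isolated) | O=C1O[C@@H](C/C(C)=C/CC/C(CO[Si](C)(C)C(C)(C)C)=C\C=O)C=C1CB2OC(C)(C)C(C)(C)O2 | intermediate
20 | borate ester: O-6 pinacolborate of 21 (not isolated) | C=C1C(=O)O[C@H]2C/C(C)=C/CC/C(CO[Si](C)(C)C(C)(C)C)=C\[C@@H](OB3OC(C)(C)C(C)(C)O3)[C@H]12 | intermediate
21 | (3aS,4R,5E,9E,11aS)-6-{[(tert-butyldimethylsilyl)oxy]methyl}-4-hydroxy-10-methyl-3-methylidene-3a,4,7,8,11,11a-hexahydrocyclodeca[b]furan-2(3H)-one | C=C1C(=O)O[C@H]2C/C(C)=C/CC/C(CO[Si](C)(C)C(C)(C)C)=C\[C@@H](O)[C@H]12 | intermediate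
22 | (3aS,4R,5E,9E,11aS)-4-hydroxy-6-(hydroxymethyl)-10-methyl-3-methylidene-3a,4,7,8,11,11a-hexahydrocyclodeca[b]furan-2(3H)-one | C=C1C(=O)O[C@H]2C/C(C)=C/CC/C(CO)=C\[C@@H](O)[C@H]12 | intermediate
23 | ethyl but-2-ynoate | CC#CC(=O)OCC | starting material
24 | vinylalane: ethyl (2E)-2-[bis(2-methylpropyl)alumanyl]but-2-enoate (not isolated) | CCOC(=O)/C(=C\C)[Al](CC(C)C)CC(C)C | intermediate
25 | ethyl (2Z)-2-(hydroxymethyl)but-2-enoate | CCOC(=O)/C(=C\C)CO | intermediate
26 | (2Z)-2-(hydroxymethyl)but-2-enoic acid | OC(=O)/C(=C\C)CO | intermediate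
27 | (2Z)-2-[(acetyloxy)methyl]but-2-enoic acid | OC(=O)/C(=C\C)COC(C)=O | intermediate
28 | mixed anhydride: (2Z)-2-[(acetyloxy)methyl]but-2-enoic 2,4,6-trichlorobenzoic anhydride (not isolated) | O=C(OC(=O)/C(=C\C)COC(C)=O)c1c(Cl)cc(Cl)cc1Cl | intermediate
29 | [(3aS,4R,5E,9E,11aS)-4-hydroxy-10-methyl-3-methylidene-2-oxo-2,3,3a,4,7,8,11,11a-octahydrocyclodeca[b]furan-6-yl]methyl (2Z)-2-[(acetyloxy)methyl]but-2-enoate (CNP0184624.2) | C=C1C(=O)O[C@H]2C/C(C)=C/CC/C(COC(=O)/C(=C\C)COC(C)=O)=C\[C@@H](O)[C@H]12 | target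

**Step count and risks**

Total step count: 15. Longest linear sequence: 10 steps (1 to 29 through steps 1, 2, 4, 5, 7, 8, 9, 10, 11, 15).

Three steps most likely to fail:

Step 10 (the proposed new ring closure; the weakly nucleophilic boronate may not close the ten-membered ring or may give the wrong C-6 epimer). The fallback uses known chemistry, sets out from 17 and comes back at 21. MnO2 oxidises 17 to (2E,6E)-8-[(2S)-4-bromo-5-oxo-2,5-dihydrofuran-2-yl]-3-{[(tert-butyldimethylsilyl)oxy]methyl}-7-methylocta-2,6-dienal F1. Stille coupling with Bu3SnCH2OH (Pd(PPh3)4, dioxane, 90 °C) gives (2E,6E)-3-{[(tert-butyldimethylsilyl)oxy]methyl}-8-[(2S)-4-(hydroxymethyl)-5-oxo-2,5-dihydrofuran-2-yl]-7-methylocta-2,6-dienal F2. CBr4/PPh3 gives (2E,6E)-8-[(2S)-4-(bromomethyl)-5-oxo-2,5-dihydrofuran-2-yl]-3-{[(tert-butyldimethylsilyl)oxy]methyl}-7-methylocta-2,6-dienal F3. Slow addition of F3 to CrCl2 in THF at high dilution (Barbier/Nozaki–Hiyama-type allylation through the trivalent allylchromium, anti-selective via the same chair) gives 21.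

Step 7 (one-pot aminoxylation/bromo-olefination on a polyfunctional aldehyde; the 2E/2Z ratio or the labile aminoxy aldehyde may limit it). The fallback sets out from 9 and comes back at 18. The aminoxylation is run as before, but the olefination uses the unbrominated phosphonate 10 (KN(SiMe3)2, 18-crown-6, THF, −78 °C; Still–Gennari), giving methyl (2Z,4S,6E,10E)-10-{[(tert-butyldimethylsilyl)oxy]methyl}-6-methyl-4-[(phenylamino)oxy]-12-[(triethylsilyl)oxy]dodeca-2,6,10-trienoate F4. Cu(OAc)2 in MeOH, then PPTS, gives (5S)-5-[(2E,6E)-6-{[(tert-butyldimethylsilyl)oxy]methyl}-8-hydroxy-2-methylocta-2,6-dien-1-yl]furan-2(5H)-one F5. I2/pyridine in CH2Cl2 at 0 °C (α-iodination by addition–elimination) gives (5S)-5-[(2E,6E)-6-{[(tert-butyldimethylsilyl)oxy]methyl}-8-hydroxy-2-methylocta-2,6-dien-1-yl]-3-iodofuran-2(5H)-one F6. F6 takes the place of 17 in the Negishi coupling of step 9 and gives 18.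

Step 15 (site selectivity between the two hydroxyls, and possible isomerisation of the activated Z-acid). The fallback sets out from 22 and comes back at 29 with no new compound: Mitsunobu esterification (PPh3, diisopropyl azodicarboxylate, 27, THF, 0 °C). Here the primary allylic alcohol is activated instead of the acid, so the carboxylate is never converted into an isomerisation-prone acyl donor and the hindered secondary C-6 alcohol reacts far more slowly.

Further compounds
F1 | step 10 | (2E,6E)-8-[(2S)-4-bromo-5-oxo-2,5-dihydrofuran-2-yl]-3-{[(tert-butyldimethylsilyl)oxy]methyl}-7-methylocta-2,6-dienal | O=C1O[C@@H](C/C(C)=C/CC/C(CO[Si](C)(C)C(C)(C)C)=C\C=O)C=C1Br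
F2 | step 10 | (2E,6E)-3-{[(tert-butyldimethylsilyl)oxy]methyl}-8-[(2S)-4-(hydroxymethyl)-5-oxo-2,5-dihydrofuran-2-yl]-7-methylocta-2,6-dienal | O=C1O[C@@H](C/C(C)=C/CC/C(CO[Si](C)(C)C(C)(C)C)=C\C=O)C=C1CO
F3 | step 10 | (2E,6E)-8-[(2S)-4-(bromomethyl)-5-oxo-2,5-dihydrofuran-2-yl]-3-{[(tert-butyldimethylsilyl)oxy]methyl}-7-methylocta-2,6-dienal | O=C1O[C@@H](C/C(C)=C/CC/C(CO[Si](C)(C)C(C)(C)C)=C\C=O)C=C1CBr
F4 | step 7 | methyl (2Z,4S,6E,10E)-10-{[(tert-butyldimethylsilyl)oxy]methyl}-6-methyl-4-[(phenylamino)oxy]-12-[(triethylsilyl)oxy]dodeca-2,6,10-trienoate | COC(=O)/C=C\[C@@H](ONc1ccccc1)C/C(C)=C/CC/C(CO[Si](C)(C)C(C)(C)C)=C\CO[Si](CC)(CC)CC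
F5 | step 7 | (5S)-5-[(2E,6E)-6-{[(tert-butyldimethylsilyl)oxy]methyl}-8-hydroxy-2-methylocta-2,6-dien-1-yl]furan-2(5H)-one | O=C1O[C@@H](C/C(C)=C/CC/C(CO[Si](C)(C)C(C)(C)C)=C\CO)C=C1
F6 | step 7 | (5S)-5-[(2E,6E)-6-{[(tert-butyldimethylsilyl)oxy]methyl}-8-hydroxy-2-methylocta-2,6-dien-1-yl]-3-iodofuran-2(5H)-one | O=C1O[C@@H](C/C(C)=C/CC/C(CO[Si](C)(C)C(C)(C)C)=C\CO)C=C1I
F0 | step 15 | none | none
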